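The data were computed for an exercise; scatter was added.

Slowness is the first thing Tuesday's run shows. The starting material, charged at 28 mM, is down to 10 % by the first reading at 0.167 h, yet over the following hours the target sinks from 45 % to 11 % and the isomer of the product from 18 % to 6 %.

| flask | starting material | remark | time |
|---|---|---|---|
| Tuesday's | 28 mM | run made earlier |  |
| Saturday's | 44 mM | run made earlier |  |
| flask | 20 mM |  | 3.0 h |

- Tuesday's (time / h: isomer of the product / %, target / %, starting material / %): 0.167: 18, 45, 10; 0.500: 14, 34, 5; 0.833: 12, 23, 6; 1.33: 9, 18, 4; 2.00: 5, 14, 3; 2.50: 4, 12, 0; 3.00: 6, 11, 2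
- Saturday's (time / h: isomer of the product / %, target / %, starting material / %): 0.417: 13, 25, 9; 0.833: 6, 15, 6; 1.33: 3, 14, 4; 1.50: 2, 15, 4; 2.00: 1, 11, 5; 2.50: 4, 6, 0; 3.00: 2, 4, 0

(each reading ± 2 percentage points)

- ratio of isomer of the product to target at 2.5 s
- ratio of isomer of the product to target at 2.5 min
- ratio of isomer of the product to target at 3.0 h

When two substances lose the same fraction of themselves each hour, their ratio stands still however slow the loss, so at a late time you need that ratio and not the speed of the fading. Your first answer is the ratio at the first reading of Tuesday's run, 0.400. Put back against that run's last target reading, it expects 4.40 % of isomer where the reading is 6 %, a gap of 1.6 percentage points against a scatter of 2 points, so the ratio survives the round.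

Go round once more with the whole run. The summed isomer readings of Tuesday's run over its summed target readings come to 0.433, and this reading I call R, the plateau ratio. Saturday's run pools to 0.344, but its isomer readings go down to 1 %, with the same scatter. My own reckoning for the flask charged at 20 mM is R at 3.0 h, and R less firmly at 2.5 min, which lies earlier than the first reading of Tuesday's run. At 2.5 s I give no number, since a plateau need not yet stand there.

The forecast gives 0.4 at 3.0 h (range 0.27 to 0.55), slightly under R, and 0.4 at 2.5 min (range 0.22 to 0.7). At 2.5 s it also gives 0.4 (range 0.05 to 1.5), calling that “a guess with a wide range”.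

The flask gives 0.0490 at 2.5 s, 0.356 at 2.5 min and 0.441 at 3.0 h.

    2 starting material → self-condensation product (k = 0.560 M⁻¹ s⁻¹)
    starting material ⇌ isomer of the product (K = 2.10, k = 0.0180 s⁻¹)
    starting material ⇌ dormant form (K = 0.410, k = 0.00110 s⁻¹)
    starting material ⇌ target (K = 4.80, k = 0.410 s⁻¹)

The earliest value stands beside the rate constant of the step to the isomer over that of the step to the target, 0.0439: kinetic control at the start, thermodynamic control at the end. R times the target of the flask at 3.0 h, 12.8 %, gives 5.54 % of isomer, and the flask holds 5.63 %. In the neighbour flask charged at 8.0 mM, R times its 23.9 % of target gives 10.3 %, and that flask holds 10.5 % of isomer.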